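A small charge of substrate, with no target in it, went into each of 3 flasks, and the target it forms speeds its own formation.

all flasks: substrate 0.050 M; time 20 min

| charge | temperature |
|---|---|
| dawn | 60 °C |
| midnight | 85 °C |
| winter | 35 °C |

    substrate + 2 target → 3 target (k1 = 3.5 M⁻² s⁻¹, Ea1 = 52.0 kJ mol⁻¹)
    substrate → target (k2 = 5.3 × 10⁻⁵ s⁻¹, Ea2 = 109 kJ mol⁻¹)
    target → over-reaction product (k3 = 3.0 × 10⁻⁶ s⁻¹, Ea3 = 115 kJ mol⁻¹)
    (constants at 35 °C)

- a step written with two of one species runs at k times the square of its concentration and takes two of it each time
- at 35 °C the constants are as listed, elsewhere as the activation energies make them

1. the flask with the highest amount of target, in percent of the substrate charged ("all alike" if they lie within 1.5 percentage points) (dawn / midnight / winter / all alike)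
2. final target, as a percentage of the substrate charged, in dawn
3. final target, as a percentage of the substrate charged, in midnight
4. final target, as a percentage of the substrate charged, in winter

I reckoned in fractions of the charge. Early on the substrate fraction is close to one, so I froze it there. The target fraction then grew at the rate constant of the direct step, plus the self-feeding step (autocatalysis), whose constant times the squared charge concentration multiplies the square of that fraction. The two constants pair into a time constant, one over the root of their product, 24.5 min in winter. For winter I reckoned 0.817: this is the ignition number, the time in the flask over that time constant. The frozen equation solves to a crossover fraction, where both steps run equally, times the tangent of this number, and that tangent blows up between 1 and 2.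

The winter number has a tangent close to one, so I expected winter to sit near the crossover, at 7.78%. Dawn gave 8.64 and midnight 65.7, both far past the blow-up, so I took their substrate as converted early.

One number was not enough, though, since it grows with temperature and does not contain the over-reaction. I therefore let the full charge decay by the over-reaction for the whole run, which gave 90.1% in dawn and 15.0% in midnight. My pick was dawn.

The forecast gave 91.8% for dawn, 15.6% for midnight and 7.8% for winter, and judged that “dawn is the clear winner”. The flasks gave 91.6% in dawn, 15.6% in midnight and 7.81% in winter, so dawn held the most target.

In winter the time constant of 24.5 min was longer than the run of 20 min, and 92% of the substrate still stood at the end beside 7.81% target. Run to 200 min, the same winter flask had a reckoned ignition number of 8.17, close to the 8.64 of dawn, and its substrate was down to 0% with target at 97.1%.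

The constants were set for the occasion; the result is computed.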